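**Analysis of the target**

The target (19) is an elemane-type sesquiterpene lactone. In elemane numbering the cyclohexane is C5–C10: C10 carries the methyl C14 and the vinyl group C1=C2, C9 is the methylene, C8 carries the acetate, C7 and C6 are the ring-fusion carbons, and C5 carries the isopropenyl group C4(=C3)C15. This ring is cis-fused through C6–O and C7–C11 to a γ-lactone (O–C12(=O)–C11), whose α-carbon C11 bears the methyl C13 and the angelate. Five of the six stereocentres are contiguous on the carbocycle (10R, 5R, 6S, 7R, 8S); the sixth (11S) is a fully substituted carbinol carbon. Going round the ring, vinyl (C10) and isopropenyl (C5) are trans, isopropenyl and O6 trans, O6 and C11 cis, C11 and the C8 acetate trans, and the angelate sits on the convex face of the bicycle, cis to H7. The hardest bond is C5–C10: it joins the quaternary C10 to the tertiary C5 and is the central σ-bond of the hexa-1,5-diene C2=C1–C10–C5–C4=C3. Three unactivated olefins of similar reactivity (vinyl, isopropenyl, and any ring olefin used on the way) exclude unselective hydroboration, epoxidation or hydrogenation once they are present. The sensitive groups are the angelate (Z to E isomerisation to the tiglate), the tertiary α-acyloxy lactone, a secondary acetate that can migrate to a neighbouring alkoxide, and, in acyclic precursors, the 1,5-diene (thermal Cope rearrangement) and the α-isopropenyl carbonyl stereocentre at C5 (epimerisation, conjugation).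

**Retrosynthetic reasoning**

The angelate is the most fragile group and sits on a tertiary oxygen, so 19 is cut first at the C11–O acyl bond to hydroxy lactone 18. The acetate of 18 is cut next to diol 17, because a secondary hydroxyl can be acetylated in the presence of the tertiary one, whereas the reverse order cannot be done selectively.

The C11–O bond of 17 is cut to give lactone 16. The forward reaction is oxidation of the lactone enolate, which is planar at C11, so the configuration there is decided only by the shape of the cis-fused bicycle (attack on the convex face). The C11 configuration of 16 therefore does not matter.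

The C7–C11 and C8–O bonds are cut together, leading through acetal 14 to bromoacetal 12 and cyclohexenol 11. A two-carbon radical tethered to O6 must close onto C7 on the face of O6, which gives the cis ring fusion. The C8 radical left behind is then trapped by oxygen on the opposite face, which gives the trans C7/C8 relationship. This is a radical process, so the vinyl and isopropenyl groups are spectators, and C7 and C8 are both set from C6 alone.

The ring olefin C7=C8 of 11 is cut by a metathesis transform to the acyclic carbinol 10, and the C6–C7 bond of 10 is cut to aldehyde 9 and a vinyl nucleophile. The forward addition must set C6 from C5; the Felkin–Anh preference with the quaternary C10 as the large group gives the required isomer. Aldehyde 9 comes from acid 7 through alcohol 8 by redox adjustment.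

Acid 7 is a γ,δ-unsaturated acid with the quaternary carbon in the β position, which is the retron of an ester-enolate [3,3] shift. Cutting C5–C10 leads to the achiral ester 5. This cut is made here, and not at a ring bond next to oxygen, because it removes the quaternary centre and its neighbour in one operation, delivers vinyl and isopropenyl in their final form, and leaves a precursor without any stereocentre. The forward reaction must control the C5/C10 relative configuration (olefin and enolate geometry) and the absolute sense (a chiral boron controller).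

Ester 5 is cut at the acyl–oxygen bond to acid 4 and the E-allylic alcohol 3. Alcohol 3 is made from enyne 1 by methylmetalation and hydroxymethylation, which gives the trisubstituted olefin as one geometric isomer.

**Alternatives that were turned down**

Alternative 1: the textbook (biomimetic) disconnection.
- Disconnection: the C5–C10 bond is formed and a C2–C3 bond broken in a Cope rearrangement of the ten-membered germacranolide A1.
- Forward key step: thermolysis of A1, which contracts the cyclodeca-1(10),4-diene to the divinylcyclohexane.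
- Why turned down: A1 already holds four of the six stereocentres, both esters and an E,E-cyclodecadiene, so the precursor is harder to make than the product. The C5/C10 pair of the target has the opposite sense, relative to C7, to the pair that the usual chair-like conformer of such a diene gives, so the outcome would depend on a conformer population that cannot be predicted with confidence. The temperature needed threatens the allylic C6–O lactone bond and the angelate.

Alternative 2: a pyranone Diels–Alder.
- Disconnection: the C5–C10 and C8–C9 bonds are formed in a [4+2] addition of 2H-pyran-2-one A2 and 2-methylprop-2-enal A3.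
- Forward key step: the cycloaddition gives bicyclic lactone A4. Its bridge holds the future isopropenyl carbon C4 on C5 and the C8 oxygen cis to each other, and its formyl group becomes the vinyl group.
- Why turned down: there is no established enantioselective version for this diene with an α-substituted enal, and regio- and endo/exo control with A3 are uncertain. The olefin left in A4 lies at C6=C7, where oxygen at C6 and carbon at C7 are needed on the face that is hindered in the bicycle and, after bridge opening, anti to the C8 oxygen. The workable sequences (oxidation to the enone, epoxidation, Wharton transposition) delete the C8 oxygen that the cycloaddition had placed, so the gain of the key step is paid back in steps.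

Alternative 3: conjugate addition with enolate trapping.
- Disconnection: the C10–C1 (vinyl) and C5–C4 bonds are formed on a preformed ring.
- Forward key step: vinyl cuprate addition to silyloxy enone A5, anti to the C8 substituent, with trapping of the enolate at C5 to give ketone A6.
- Why turned down: an isopropenyl group cannot be delivered directly to the enolate, and the aldol–dehydration detour gives the conjugated isopropylidene ketone. C5 stays epimerisable next to the C6 ketone. The later bond to C7 needs an enolate between the carbonyl and the β-silyloxy group, which eliminates towards a cresol-type aromatic, and would enter anti to O6 where the target needs cis. The route is mostly redox and protecting-group work on the ring.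

Key step: step 3

Assumption 1: pent-1-en-4-yne (1) and 3-methylbut-3-enoic acid (4) are taken as catalogue compounds.
Assumption 2: the (S,S)-controller is assigned to the (2R,3R)-acid 7 by analogy with its use on simple (E)-allylic esters; if the opposite sense is found, the (R,R)-controller is used with no other change.

**Route**

Step 1
Reactants: 1 pent-1-en-4-yne
Product: 3 (2E)-3-methylhexa-2,5-dien-1-ol, via vinylalane 2 (not isolated)
Conditions: Me3Al, Cp2ZrCl2 (0.25 equiv), CH2Cl2, 0 °C to rt; then n-BuLi, (CH2O)n, THF, 0 °C to rt; aq. HCl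
Reagents that add atoms: trimethylaluminium C[Al](C)C; formaldehyde (from paraformaldehyde) C=O
Why: Zirconium-catalysed carboalumination (Negishi) adds methyl and aluminium syn across the terminal alkyne, with methyl on the internal carbon, and leaves the isolated olefin alone; hydroxymethylation of the derived alanate goes with retention and fixes the E geometry that step 3 needs.

Step 2
Reactants: 3 (2E)-3-methylhexa-2,5-dien-1-ol; 4 3-methylbut-3-enoic acid
Product: 5 (2E)-3-methylhexa-2,5-dien-1-yl 3-methylbut-3-enoate
Conditions: N,N'-diisopropylcarbodiimide, DMAP (5 mol%), CH2Cl2, −20 °C to 0 °C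
Reagents that add atoms: none
Why: Carbodiimide (Steglich) esterification at low temperature with little DMAP joins the two achiral fragments without moving the β,γ-double bond of 4 into conjugation.

Step 3
Reactants: 5 (2E)-3-methylhexa-2,5-dien-1-yl 3-methylbut-3-enoate
Product: 7 (2R,3R)-3-ethenyl-3-methyl-2-(prop-1-en-2-yl)hex-5-enoic acid, via boron ketene acetal 6 (not isolated)
Conditions: (1S,2S)-N,N'-bis{[3,5-bis(trifluoromethyl)phenyl]sulfonyl}-1,2-diphenylethane-1,2-diamine, BBr3, CH2Cl2, rt, then evaporation; 5, Et3N, toluene–hexane, −78 °C, then 4 °C; aqueous work-up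
Reagents that add atoms: none
Why: Enantioselective Ireland–Claisen rearrangement: the bromoborane made in the flask binds the ester carbonyl, Et3N removes the doubly activated α-proton (allylic and α to the carbonyl), and boron ketene acetal 6 undergoes the [3,3] shift through a chair transition state on warming. The closest known reaction type is the same controller-mediated rearrangement of (E)-allylic esters of simple acids, for which Et3N in toluene–hexane is expected to give the enolate with the α-substituent cis to the allyloxy oxygen. No ring is closed; the six-membered array exists only in the transition state, and the bond formed is C5–C10, the quaternary–tertiary bond of the target. C10 is set by the E geometry of the allylic olefin (C9 pseudo-equatorial, methyl pseudo-axial) and C5 by the enolate geometry (isopropenyl pseudo-axial), which together place vinyl and isopropenyl anti as the target requires. The absolute sense comes from the C2-symmetric diazaborolidine, whose sulfonyl groups shield one face of the enolate. The step needs bonding at the α- and not the γ-carbon of the dienolate (only the α-carbon can reach C10 in a six-membered array), chair over boat (nothing constrains the acyclic system) and a single enolisable ester (5 has only one). Vinyl and isopropenyl appear directly in their final form, and the temperature stays far below that of a Cope rearrangement of the product.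

Step 4
Reactants: 7 (2R,3R)-3-ethenyl-3-methyl-2-(prop-1-en-2-yl)hex-5-enoic acid
Product: 8 (2R,3R)-3-ethenyl-3-methyl-2-(prop-1-en-2-yl)hex-5-en-1-ol
Conditions: LiAlH4, Et2O, 0 °C to rt
Reagents that add atoms: none
Why: Hydride reduction of the acid to the primary alcohol touches neither the olefins nor the C5 stereocentre.

Step 5
Reactants: 8 (2R,3R)-3-ethenyl-3-methyl-2-(prop-1-en-2-yl)hex-5-en-1-ol
Product: 9 (2R,3R)-3-ethenyl-3-methyl-2-(prop-1-en-2-yl)hex-5-enal
Conditions: Dess–Martin periodinane, pyridine, CH2Cl2, 0 °C; used crude
Reagents that add atoms: none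
Why: Buffered Dess–Martin oxidation is non-enolising; the aldehyde is not stored because its α-proton is both allylic and α to the formyl group.

Step 6
Reactants: 9 (2R,3R)-3-ethenyl-3-methyl-2-(prop-1-en-2-yl)hex-5-enal
Product: 10 (3R,4R,5R)-5-ethenyl-5-methyl-4-(prop-1-en-2-yl)octa-1,7-dien-3-ol
Conditions: vinylmagnesium bromide, CeCl3, THF, −78 °C
Reagents that add atoms: vinylmagnesium bromide C=C[Mg]Br
Why: The organocerium reagent adds to the hindered aldehyde without enolising it; Felkin–Anh control, with the quaternary C10 as the large group anti to the nucleophile and hydrogen as the small group, should give the C6 carbinol that ends trans to isopropenyl on the ring.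

Step 7
Reactants: 10 (3R,4R,5R)-5-ethenyl-5-methyl-4-(prop-1-en-2-yl)octa-1,7-dien-3-ol
Product: 11 (1R,5R,6R)-5-ethenyl-5-methyl-6-(prop-1-en-2-yl)cyclohex-2-en-1-ol
Conditions: first-generation Grubbs catalyst RuCl2(PCy3)2(=CHPh) (5 mol%), CH2Cl2 (0.005 M), 40 °C
Reagents that add atoms: none
Why: Ring-closing metathesis: the catalyst loads on the unhindered allyl terminus and closes the six-membered ring onto the carbinol vinyl group (C7=C8), while the 1,1-disubstituted isopropenyl group and the vinyl group on the quaternary carbon are poor partners for this catalyst.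

Step 8
Reactants: 11 (1R,5R,6R)-5-ethenyl-5-methyl-6-(prop-1-en-2-yl)cyclohex-2-en-1-ol
Product: 12 (3R,4R,5R)-3-(2-bromo-1-ethoxypropoxy)-5-ethenyl-5-methyl-4-(prop-1-en-2-yl)cyclohex-1-ene (mixture at the two side-chain centres)
Conditions: N-bromosuccinimide, ethyl prop-1-enyl ether, CH2Cl2, −40 °C to 0 °C
Reagents that add atoms: N-bromosuccinimide O=C1CCC(=O)N1Br; ethyl prop-1-enyl ether CC=COCC
Why: Bromoacetalisation (first stage of a Ueno–Stork sequence): the electron-rich enol ether is brominated far faster than the three other olefins and the C6 hydroxyl opens the bromonium ion at the acetal carbon; the two new centres are erased later.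

Step 9
Reactants: 12 (3R,4R,5R)-3-(2-bromo-1-ethoxypropoxy)-5-ethenyl-5-methyl-4-(prop-1-en-2-yl)cyclohex-1-ene
Product: 14 (3aR,4S,6R,7R,7aS)-2-ethoxy-6-ethenyl-3,6-dimethyl-7-(prop-1-en-2-yl)octahydro-1-benzofuran-4-ol (mixture at C2 and C3), via hydroperoxide 13 (not isolated)
Conditions: Bu3SnH (slow addition), Et3B (cat.), dry air, toluene, 0 °C; then PPh3
Reagents that add atoms: dioxygen O=O
Why: Oxygenative radical cyclisation of a bromoacetal: the C11 radical closes 5-exo onto C7 from the face of the O6 tether (cis fusion, C11 β), and the C8 radical is captured by O2 on the convex face, anti to the new C7–C11 bond, which sets C8–O trans to C11; PPh3 reduces hydroperoxide 13.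

Step 10
Reactants: 14 (3aR,4S,6R,7R,7aS)-2-ethoxy-6-ethenyl-3,6-dimethyl-7-(prop-1-en-2-yl)octahydro-1-benzofuran-4-ol
Product: 16 (3aR,4S,6R,7R,7aS)-6-ethenyl-4-hydroxy-3,6-dimethyl-7-(prop-1-en-2-yl)hexahydro-1-benzofuran-2(3H)-one (mixture at C3), via lactol 15 (not isolated)
Conditions: 1 M HCl, THF, rt; then Ag2CO3 on Celite, toluene, 80 °C
Reagents that add atoms: water O
Why: Acid hydrolysis of the mixed acetal gives lactol 15, and Ag2CO3 on Celite oxidises lactols much faster than secondary alcohols, so the C8 hydroxyl survives; the C11 mixture is erased in step 11.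

Step 11
Reactants: 16 (3aR,4S,6R,7R,7aS)-6-ethenyl-4-hydroxy-3,6-dimethyl-7-(prop-1-en-2-yl)hexahydro-1-benzofuran-2(3H)-one
Product: 17 (3S,3aR,4S,6R,7R,7aS)-6-ethenyl-3,4-dihydroxy-3,6-dimethyl-7-(prop-1-en-2-yl)hexahydro-1-benzofuran-2(3H)-one
Conditions: KN(SiMe3)2 (2.3 equiv), THF, −78 °C; 2-(phenylsulfonyl)-3-phenyloxaziridine, −78 °C; aq. NH4Cl
Reagents that add atoms: 2-(phenylsulfonyl)-3-phenyloxaziridine O=S(=O)(N1OC1c1ccccc1)c1ccccc1
Why: Double deprotonation (alkoxide, then lactone enolate) and enolate hydroxylation; the planar enolate is attacked on the convex face of the cis-fused bicycle, cis to H7, which puts the hydroxyl exo and the C13 methyl endo as in the target.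

Step 12
Reactants: 17 (3S,3aR,4S,6R,7R,7aS)-6-ethenyl-3,4-dihydroxy-3,6-dimethyl-7-(prop-1-en-2-yl)hexahydro-1-benzofuran-2(3H)-one
Product: 18 (3S,3aR,4S,6R,7R,7aS)-6-ethenyl-3-hydroxy-3,6-dimethyl-2-oxo-7-(prop-1-en-2-yl)octahydro-1-benzofuran-4-yl acetate
Conditions: Ac2O, pyridine, CH2Cl2, 0 °C to rt (no DMAP)
Reagents that add atoms: acetic anhydride CC(=O)OC(C)=O
Why: The secondary C8 hydroxyl is acetylated under conditions that leave the tertiary α-hydroxy lactone untouched.

Step 13
Reactants: 18 (3S,3aR,4S,6R,7R,7aS)-6-ethenyl-3-hydroxy-3,6-dimethyl-2-oxo-7-(prop-1-en-2-yl)octahydro-1-benzofuran-4-yl acetate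
Product: 19 (3S,3aR,4S,6R,7R,7aS)-4-(acetyloxy)-6-ethenyl-3,6-dimethyl-2-oxo-7-(prop-1-en-2-yl)octahydro-1-benzofuran-3-yl (2Z)-2-methylbut-2-enoate
Conditions: (2Z)-2-methylbut-2-enoic acid, 2,4,6-trichlorobenzoyl chloride, Et3N, toluene, rt; then 18, 80 °C
Reagents that add atoms: (2Z)-2-methylbut-2-enoic acid C/C=C(/C)C(=O)O
Why: Mixed-anhydride (Yamaguchi-type) esterification run without a nucleophilic catalyst is the established way to form angelates without Z to E isomerisation; no alkoxide is generated, so the C8 acetate should not migrate.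

**Compound list**

1 | pent-1-en-4-yne | C#CCC=C | starting material
2 | dimethyl[(1E)-2-methylpenta-1,4-dien-1-yl]alumane | C[Al](C)/C=C(\C)CC=C | intermediate (not isolated)
3 | (2E)-3-methylhexa-2,5-dien-1-ol | OC/C=C(\C)CC=C | intermediate
4 | 3-methylbut-3-enoic acid | C=C(C)CC(=O)O | starting material
5 | (2E)-3-methylhexa-2,5-dien-1-yl 3-methylbut-3-enoate | C=C(C)CC(=O)OC/C=C(\C)CC=C | intermediate
6 | boron ketene acetal of 5 with the (4S,5S)-1,3-bis{[3,5-bis(trifluoromethyl)phenyl]sulfonyl}-4,5-diphenyl-1,3,2-diazaborolidin-2-yl group on oxygen, isopropenyl cis to the allyloxy oxygen | C=C(C)/C=C(\OC/C=C(\C)CC=C)OB1N(S(=O)(=O)c2cc(cc(c2)C(F)(F)F)C(F)(F)F)[C@@H](c2ccccc2)[C@H](c2ccccc2)N1S(=O)(=O)c1cc(cc(c1)C(F)(F)F)C(F)(F)F | intermediate (not isolated)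
7 | (2R,3R)-3-ethenyl-3-methyl-2-(prop-1-en-2-yl)hex-5-enoic acid | C=C[C@@]([C@H](C(=O)O)C(=C)C)(C)CC=C | intermediate
8 | (2R,3R)-3-ethenyl-3-methyl-2-(prop-1-en-2-yl)hex-5-en-1-ol | C=C[C@@]([C@H](CO)C(=C)C)(C)CC=C | intermediate
9 | (2R,3R)-3-ethenyl-3-methyl-2-(prop-1-en-2-yl)hex-5-enal | C=C[C@@]([C@H](C=O)C(=C)C)(C)CC=C | intermediate
10 | (3R,4R,5R)-5-ethenyl-5-methyl-4-(prop-1-en-2-yl)octa-1,7-dien-3-ol | C=C[C@@]([C@H]([C@H](O)C=C)C(=C)C)(C)CC=C | intermediate
11 | (1R,5R,6R)-5-ethenyl-5-methyl-6-(prop-1-en-2-yl)cyclohex-2-en-1-ol | C=C[C@@]1(C)CC=C[C@@H](O)[C@@H]1C(=C)C | intermediate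
12 | (3R,4R,5R)-3-(2-bromo-1-ethoxypropoxy)-5-ethenyl-5-methyl-4-(prop-1-en-2-yl)cyclohex-1-ene | C=C[C@@]1(C)CC=C[C@@H](OC(OCC)C(C)Br)[C@@H]1C(=C)C | intermediate
13 | (3aS,4S,6R,7R,7aS)-2-ethoxy-6-ethenyl-4-hydroperoxy-3,6-dimethyl-7-(prop-1-en-2-yl)octahydro-1-benzofuran | C=C[C@@]1(C)C[C@H](OO)[C@@H]2[C@@H](OC(OCC)C2C)[C@@H]1C(=C)C | intermediate (not isolated)
14 | (3aR,4S,6R,7R,7aS)-2-ethoxy-6-ethenyl-3,6-dimethyl-7-(prop-1-en-2-yl)octahydro-1-benzofuran-4-ol | C=C[C@@]1(C)C[C@H](O)[C@@H]2[C@@H](OC(OCC)C2C)[C@@H]1C(=C)C | intermediate
15 | (3aR,4S,6R,7R,7aS)-6-ethenyl-3,6-dimethyl-7-(prop-1-en-2-yl)octahydro-1-benzofuran-2,4-diol | C=C[C@@]1(C)C[C@H](O)[C@@H]2[C@@H](OC(O)C2C)[C@@H]1C(=C)C | intermediate (not isolated)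
16 | (3aR,4S,6R,7R,7aS)-6-ethenyl-4-hydroxy-3,6-dimethyl-7-(prop-1-en-2-yl)hexahydro-1-benzofuran-2(3H)-one | C=C[C@@]1(C)C[C@H](O)[C@@H]2[C@@H](OC(=O)C2C)[C@@H]1C(=C)C | intermediate
17 | (3S,3aR,4S,6R,7R,7aS)-6-ethenyl-3,4-dihydroxy-3,6-dimethyl-7-(prop-1-en-2-yl)hexahydro-1-benzofuran-2(3H)-one | C=C[C@@]1(C)C[C@H](O)[C@@H]2[C@@H](OC(=O)[C@@]2(C)O)[C@@H]1C(=C)C | intermediate
18 | (3S,3aR,4S,6R,7R,7aS)-6-ethenyl-3-hydroxy-3,6-dimethyl-2-oxo-7-(prop-1-en-2-yl)octahydro-1-benzofuran-4-yl acetate | C=C[C@@]1(C)C[C@H](OC(C)=O)[C@@H]2[C@@H](OC(=O)[C@@]2(C)O)[C@@H]1C(=C)C | intermediate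
19 | (3S,3aR,4S,6R,7R,7aS)-4-(acetyloxy)-6-ethenyl-3,6-dimethyl-2-oxo-7-(prop-1-en-2-yl)octahydro-1-benzofuran-3-yl (2Z)-2-methylbut-2-enoate | C=C[C@@]1(C)C[C@H](OC(C)=O)[C@@H]2[C@@H](OC(=O)[C@@]2(C)OC(=O)/C(C)=C\C)[C@@H]1C(=C)C | target

**Step count and risk**

Total step count: 13. Longest linear sequence: 13 steps (1 to 19); acid 4 enters at step 2. No protecting group is used.

Least certain steps:

Step 3 (key step).
- What may go wrong: erosion of the enolate geometry, which would give the C5 epimer; incomplete or reversed facial discrimination by the controller; slow rearrangement because the allyl terminus is fully substituted.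
- Fallback: it sets out from 5 and comes back at 7. Enolisation of 5 with LiN(iPr)2 and Me3SiCl in THF at −78 °C gives the trimethylsilyl ketene acetal F1, which rearranges on warming to rt; hydrolysis gives the racemic anti acid, that is 7 together with its enantiomer, (2S,3S)-3-ethenyl-3-methyl-2-(prop-1-en-2-yl)hex-5-enoic acid F2. Classical resolution by crystallisation of the 1-phenylethanaminium salt F3 (from the appropriate enantiomer of the amine) and acidification returns 7.

Step 6.
- What may go wrong: poor facial selectivity in the addition, if the isopropenyl group competes with the quaternary carbon for the anti position, and enolisation of the aldehyde with loss of the C5 configuration.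
- Fallback: it sets out from 10 obtained as a mixture with its C3 epimer and comes back at 11. The mixture is taken through step 7, the unwanted (1S,5R,6R)-5-ethenyl-5-methyl-6-(prop-1-en-2-yl)cyclohex-2-en-1-ol F4 is separated and inverted by Mitsunobu esterification (4-nitrobenzoic acid, PPh3, diisopropyl azodicarboxylate) to (1R,5R,6R)-5-ethenyl-5-methyl-6-(prop-1-en-2-yl)cyclohex-2-en-1-yl 4-nitrobenzoate F5, and methanolysis (K2CO3, MeOH) gives 11.

Step 7.
- What may go wrong: ring closure in the wrong direction (five-membered rings through the isopropenyl group or through the vinyl group on the quaternary carbon), olefin migration, or oligomerisation.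
- Fallback: it sets out from 9 and comes back at 11. Addition of (Z)-prop-1-enylmagnesium bromide/CeCl3 in place of the vinyl reagent gives (2Z,4R,5R,6R)-6-ethenyl-6-methyl-5-(prop-1-en-2-yl)nona-2,8-dien-4-ol F6. Its internal olefin cannot load the catalyst, so the ruthenium carbene can only form at the allyl terminus and closes onto the propenyl group with loss of propene, giving 11.

Step 9.
- What may go wrong: capture of the first radical by oxygen before it cyclises, incomplete facial selectivity of the oxygen capture at C8 (the axial C14 methyl lies on the same face), and further reactions of peroxyl radicals with the olefins.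
- Fallback: it sets out from 12 and comes back at 14. Cyclisation with Bu3SnH in the presence of excess 2,2,6,6-tetramethylpiperidin-1-oxyl (benzene, 70 °C, slow addition) traps the C8 radical as (3aS,4S,6R,7R,7aS)-2-ethoxy-6-ethenyl-3,6-dimethyl-7-(prop-1-en-2-yl)-4-[(2,2,6,6-tetramethylpiperidin-1-yl)oxy]octahydro-1-benzofuran F7 with no oxygen present, and N–O cleavage with zinc in acetic acid gives 14.

Step 13.
- What may go wrong: slow acylation of the tertiary hydroxyl, isomerisation of the angeloyl group to the tiglate on prolonged heating, and acetyl migration.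
- Fallback: it sets out from 18 and comes back at 19. Acylation with 2-[bis(2,2,2-trifluoroethoxy)phosphoryl]propanoyl chloride and Et3N (through the reactive phosphonoketene) gives (3S,3aR,4S,6R,7R,7aS)-4-(acetyloxy)-6-ethenyl-3,6-dimethyl-2-oxo-7-(prop-1-en-2-yl)octahydro-1-benzofuran-3-yl 2-[bis(2,2,2-trifluoroethoxy)phosphoryl]propanoate F8. A Z-selective Horner–Wadsworth–Emmons reaction with acetaldehyde (Still–Gennari conditions: KN(SiMe3)2, 18-crown-6, THF, −78 °C) then builds the angelate in place.

**Further compounds**

F1 | step 3 | (2E)-3-methylhexa-2,5-dien-1-yl trimethylsilyl ketene acetal of 5 (isopropenyl cis to the allyloxy oxygen) | C=C(C)/C=C(\OC/C=C(\C)CC=C)O[Si](C)(C)C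
F2 | step 3 | (2S,3S)-3-ethenyl-3-methyl-2-(prop-1-en-2-yl)hex-5-enoic acid | C=C[C@]([C@@H](C(=O)O)C(=C)C)(C)CC=C
F3 | step 3 | 1-phenylethanaminium (2R,3R)-3-ethenyl-3-methyl-2-(prop-1-en-2-yl)hex-5-enoate (the structure does not show the hand of the amine) | C=C[C@@]([C@H](C(=O)[O-])C(=C)C)(C)CC=C.CC([NH3+])c1ccccc1
F4 | step 6 | (1S,5R,6R)-5-ethenyl-5-methyl-6-(prop-1-en-2-yl)cyclohex-2-en-1-ol | C=C[C@@]1(C)CC=C[C@H](O)[C@@H]1C(=C)C
F5 | step 6 | (1R,5R,6R)-5-ethenyl-5-methyl-6-(prop-1-en-2-yl)cyclohex-2-en-1-yl 4-nitrobenzoate | C=C[C@@]1(C)CC=C[C@@H](OC(=O)c2ccc(cc2)[N+](=O)[O-])[C@@H]1C(=C)C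
F6 | step 7 | (2Z,4R,5R,6R)-6-ethenyl-6-methyl-5-(prop-1-en-2-yl)nona-2,8-dien-4-ol | C=C[C@@]([C@H]([C@H](O)/C=C\C)C(=C)C)(C)CC=C
F7 | step 9 | (3aS,4S,6R,7R,7aS)-2-ethoxy-6-ethenyl-3,6-dimethyl-7-(prop-1-en-2-yl)-4-[(2,2,6,6-tetramethylpiperidin-1-yl)oxy]octahydro-1-benzofuran | C=C[C@@]1(C)C[C@H](ON3C(C)(C)CCCC3(C)C)[C@@H]2[C@@H](OC(OCC)C2C)[C@@H]1C(=C)C
F8 | step 13 | (3S,3aR,4S,6R,7R,7aS)-4-(acetyloxy)-6-ethenyl-3,6-dimethyl-2-oxo-7-(prop-1-en-2-yl)octahydro-1-benzofuran-3-yl 2-[bis(2,2,2-trifluoroethoxy)phosphoryl]propanoate | C=C[C@@]1(C)C[C@H](OC(C)=O)[C@@H]2[C@@H](OC(=O)[C@@]2(C)OC(=O)C(C)P(=O)(OCC(F)(F)F)OCC(F)(F)F)[C@@H]1C(=C)C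
A1 | alternative 1 | (3S,3aR,4S,6E,10E,11aS)-4-(acetyloxy)-3,6,10-trimethyl-2-oxo-2,3,3a,4,5,8,9,11a-octahydrocyclodeca[b]furan-3-yl (2Z)-2-methylbut-2-enoate | CC(=O)O[C@H]1C/C(C)=C/CC/C(C)=C/[C@@H]2OC(=O)[C@@](C)(OC(=O)/C(C)=C\C)[C@H]12
A2 | alternative 2 | 2H-pyran-2-one | O=C1C=CC=CO1
A3 | alternative 2 | 2-methylprop-2-enal | CC(=C)C=O
A4 | alternative 2 | (1S,4S,5S)-5-methyl-3-oxo-2-oxabicyclo[2.2.2]oct-7-ene-5-carbaldehyde | O=C[C@@]1(C)C[C@H]2C=C[C@@H]1C(=O)O2
A5 | alternative 3 | (5S)-5-{[tert-butyl(dimethyl)silyl]oxy}-3-methylcyclohex-2-en-1-one | CC1=CC(=O)C[C@@H](O[Si](C)(C)C(C)(C)C)C1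
A6 | alternative 3 | (2R,3R,5S)-5-{[tert-butyl(dimethyl)silyl]oxy}-3-ethenyl-3-methyl-2-(prop-1-en-2-yl)cyclohexan-1-one | C=C[C@@]1(C)C[C@H](O[Si](C)(C)C(C)(C)C)CC(=O)[C@@H]1C(=C)C
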